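## Structural features

The target is a monocyclic ten-membered carbocycle, a cyclodeca-1(10),4-diene. It is numbered here C1 to C10 so that C1=C10 carries a methyl group on C10, C4=C5 carries a methyl group on C4, and C2–C3 is the two-carbon bridge between the olefins (a ring 1,5-diene). Both olefins are trisubstituted and Z, that is cis within the ring. The other side of the ring holds three contiguous stereocentres: C6, an allylic secondary alcohol (R); C7, bearing isopropyl (S); and C8, a secondary carbinol (R) that is acylated by 4-hydroxybenzoic acid and separated from C10 by the C9 methylene. In a zigzag drawing C6–O and the C7 isopropyl are syn, the C7 isopropyl and C8–O are anti, and the two oxygens are 1,3-anti. The fragile points are: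
- the aryl ester next to a free 1,3-related hydroxyl (acyl migration under base) and the free phenol;
- the allylic C6 alcohol and the medium-ring 1,5-diene (ionisation, transannular cyclisation or Cope rearrangement under acid or heat);
- β-oxygenated aldehyde intermediates, which can epimerise at C7 or eliminate.

The real difficulty is to close a strained ten-membered ring that contains two Z trisubstituted olefins while fixing C8 relative to C6 and C7. The feature exploited is that C8 is a homoallylic carbinol: the array C8(O)–C9H2–C10(CH3)=C1H is what a C1-substituted 2-methylallyl boron reagent leaves behind when it adds through C9 to a C8 aldehyde with allyl transposition. Ring, C8 and the C1=C10 geometry can therefore come from one event.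

## Logic of the disconnections

28 ⇒ 26 ⇒ 23 + 24. The C8–O acyl bond and the two O–Si bonds are cut. The ester is introduced last, onto the only free hydroxyl of 23, and both silyl groups leave together under non-basic fluoride conditions. This removes the aromatic part and leaves a ring alcohol whose two oxygens are already differentiated. The forward steps must acylate a hindered secondary alcohol and desilylate without acyl shift from C8–O to C6–O.

23 ⇒ 21. The ring bond C8–C9 is cut, the C1=C10 olefin is transposed to C9=C10 and boron is placed on C1 (retro-allylboration). This one cut removes the ring, the C8 stereocentre and the second Z olefin, and leaves an open chain with stereocentres only at C1, C6 and C7. The forward step must beat intermolecular allylation and must pass through a chair that gives Z and 8R. The chair analysis (C2 axial, C7 equatorial) requires the 1R boronate, which is the configuration built into 21.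

21 ⇒ 19. No skeletal bond is cut; the C8 aldehyde is taken back to a primary triethylsilyl ether. Aldehyde and allylboronate cannot coexist for long, so the aldehyde is released last. The forward oxidation must spare the C–B bond, the secondary silyl ether and the C7 stereocentre.

19 ⇒ 15 + 16. The C1–C10 bond is cut. C9, C10 and the C10 methyl come from a purchasable alkenylboronic ester, and C1 becomes the CH2–O carbon of a carbamate. The C1 stereocentre must then be created by reagent-controlled selection of one diastereotopic hydrogen and carried through a stereospecific 1,2-shift, in the presence of two silyl ethers and allylic hydrogens.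

15 ⇒ 14 ⇒ 13 ⇒ 11 + 8. After adjusting protecting groups and the oxidation level at C8, the C6–C7 bond is cut as an aldol. The 6,7-syn pattern with C8 as an acyl carbon is the retron of an auxiliary-controlled syn aldol, which sets both centres at once and divides the chain into an imide and an enal. The forward step must keep the Z geometry of the enal and rely on the auxiliary for the absolute sense.

11 ⇒ 9 + 10. The N–acyl bond is cut, leading to two purchasable materials. The demand is only a clean N-acylation.

8 ⇒ 7 ⇒ 6 ⇒ 5 ⇒ 4 ⇒ 2 ⇒ 1. These are functional-group changes plus cleavage of the remote trisubstituted olefin of 1, whose inner carbon becomes C1. Compound 1 already holds C1 to C6 in order, the C4 methyl and the Z C4=C5 olefin. The forward steps must oxidise the remote olefin chemoselectively and keep the two chain ends (C1 carbamate, C6 acetate) distinguishable.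

## Other disconnections considered

Alternative 1: [2,3]-Wittig contraction, cut at C6–C7.
- Cut and forward step: the carbocycle is opened to the thirteen-membered bis-allylic ether A2 (C6–O–CH2–C(CH3)=C7). n-BuLi removes a C6 hydrogen, the carbanion bonds to C7 in a [2,3]-Wittig shift while the O–CH2 bond breaks, and the ring contracts to A1 (C6–OH, C7 isopropenyl, C8–OPMB).
- In favour: ring contraction of macrocyclic diallyl ethers is an established route to ten-membered carbocycles, so on precedent it is better than the chosen closure. The large ether is easier to close, both ring olefins exist before the key step, and C6 and C7 are made together by a concerted shift with no entropic penalty at the C–C bond-forming stage.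
- Against: A2 has two allylic α-oxygen sites, and metallation at the O–CH2 group would start the shift in the wrong direction. The C6/C7 relationship and its relation to C8 depend on the folding of the macrocyclic transition state (the E geometry drawn for A2 assumes the acyclic E-to-anti preference holds in the ring). C8 needs its own asymmetric step.
- Comparison: both plans relay stereochemistry through a cyclic transition state, and here they are equal. The chosen plan fixes C6/C7 by an auxiliary and C8 by a stereodefined boronate, which is more predictable. After A1, five operations remain (selective reduction of the isopropenyl group in the presence of two ring olefins, C6–OH protection, PMB removal, esterification, deprotection) against two in the chosen plan.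

Alternative 2: allyl sulfone alkylation, cut at C2–C3.
- Cut and forward step: the open-chain precursor A4 carries a C2 allylic phenyl sulfone and a C3 allylic chloride. KN(SiMe3)2 forms the C2 carbanion, which displaces chloride and closes the ring to A3 as C2 epimers. Reductive desulfonylation would then give A5.
- In favour: alkylation of sulfone-stabilised allyl anions is a well-established closure for ten-membered 1,5-dienes. The new bond joins two methylene carbons, so no stereocentre and no olefin geometry is created in the closure, and the whole stereotriad is complete beforehand. On precedent and on stereochemical demand of the key step it is better than the chosen plan.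
- Against: the allyl sulfone anion is ambident (α versus γ attack) and the allylic chloride can react with transposition. The allyl anion can lose the Z geometry of C1=C10, and removal of an allylic sulfone can shift or isomerise the adjacent olefin. C8 must be set in a separate asymmetric step; the phellandrene-derived half supplies only C7.
- Comparison: both closures need high dilution, and here they are equal. The chosen plan makes ring, C8 and the olefin in one step. After A3 at least four operations remain (desulfonylation, PMB removal, esterification, desilylation), so step economy favours the chosen plan if its key step works.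

Alternative 3: B-alkyl Suzuki macrocyclisation, cut at C3–C4.
- Cut and forward step: the precursor A7 carries a terminal C2=C3 vinyl group and a Z C4 alkenyl iodide. 9-BBN-H adds to the vinyl group, and the boron-bearing C3 is coupled with the iodide under PdCl2(dppf) and Cs2CO3 to give A6, the bis-silylated target.
- In favour: the coupling class is known for macrocyclisation and the iodide transfers its Z geometry with retention. The ester and all three stereocentres are in place before closure, so only one desilylation follows; on steps after the key step it is better than the chosen plan (one against two).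
- Against: the vinyl group of A7 is conjugated with C1=C10, so hydroboration may not stop cleanly at C3. Aqueous carbonate meets an aryl ester and an aryl silyl ether. Closing a ten-membered ring through a strained palladacycle competes with protodeboronation, β-hydride elimination and dimerisation. Both Z olefins and C8 need separate stereoselective steps beforehand.
- Comparison: neither closure has direct precedent for this ring, but the alternative uses a better-known reaction class. The chosen plan concentrates more bond and stereocentre formation in the key step and has the shorter route to its precursor.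

Key step: step 13

Assumptions: atom labels C1–C10 are those of the target ring and are kept for all open-chain intermediates; 24 and (−)-sparteine are taken as purchasable; 2 and 3 are racemic at the oxygenated carbon that is excised in step 2; (−)-sparteine is taken to select the pro-S hydrogen of a primary alkyl carbamate, as is general for this ligand.

Design changes to the precursor route: the C8 oxygen is carried as a primary triethylsilyl ether installed together with the C6 silyl ether and converted directly into the aldehyde, and the aldehyde is diluted at once for ring closure.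

## Route

Step 1
Reactants: 1 neryl acetate
Product: 2 (Z)-5-(3,3-dimethyloxiran-2-yl)-3-methylpent-2-en-1-yl acetate
Conditions: mCPBA (1.05 equiv), CH2Cl2, 0 °C
Reagents that add atoms: 3-chloroperbenzoic acid (mCPBA), OOC(=O)c1cccc(Cl)c1
Why: Prilezhaev epoxidation; the remote trisubstituted olefin is more electron-rich than the one deactivated by the allylic acetate, so one equivalent of peracid should react there, and the racemic epoxide carbon is excised in step 2.

Step 2
Reactants: 2 (Z)-5-(3,3-dimethyloxiran-2-yl)-3-methylpent-2-en-1-yl acetate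
Product: 4 (Z)-3-methyl-6-oxohex-2-en-1-yl acetate, via glycol 3 (not isolated)
Conditions: H5IO6, THF/H2O, 0 °C → rt
Reagents that add atoms: none
Why: Acid-promoted hydration of the epoxide to glycol 3 and glycol cleavage by periodic acid in one pot; the carbon that becomes C1 is released as an aldehyde and the gem-dimethyl carbon leaves as acetone, while the Z allylic acetate is untouched.

Step 3
Reactants: 4 (Z)-3-methyl-6-oxohex-2-en-1-yl acetate
Product: 5 (Z)-6-hydroxy-3-methylhex-2-en-1-yl acetate
Conditions: NaBH4, MeOH, 0 °C
Reagents that add atoms: none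
Why: Chemoselective borohydride reduction of the aldehyde; the acetate survives short exposure at 0 °C.

Step 4
Reactants: 5 (Z)-6-hydroxy-3-methylhex-2-en-1-yl acetate
Product: 6 (Z)-6-(N,N-diisopropylcarbamoyloxy)-3-methylhex-2-en-1-yl acetate
Conditions: i-Pr2NCOCl, Et3N, DMAP (cat.), CH2Cl2, 40 °C
Reagents that add atoms: N,N-diisopropylcarbamoyl chloride, CC(C)N(C(C)C)C(Cl)=O
Why: O-carbamoylation of the primary C1 alcohol; the hindered carbamate later directs α-lithiation and tolerates every step up to then.

Step 5
Reactants: 6 (Z)-6-(N,N-diisopropylcarbamoyloxy)-3-methylhex-2-en-1-yl acetate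
Product: 7 (Z)-6-hydroxy-4-methylhex-4-en-1-yl N,N-diisopropylcarbamate
Conditions: K2CO3 (cat.), MeOH, rt
Reagents that add atoms: none
Why: Base-catalysed transesterification removes the acetate as methyl acetate; the diisopropylcarbamate is inert to methanolysis.

Step 6
Reactants: 7 (Z)-6-hydroxy-4-methylhex-4-en-1-yl N,N-diisopropylcarbamate
Product: 8 (Z)-4-methyl-6-oxohex-4-en-1-yl N,N-diisopropylcarbamate
Conditions: MnO2, CH2Cl2, rt
Reagents that add atoms: none
Why: Allylic alcohol oxidation on activated MnO2 stops at the aldehyde under neutral heterogeneous conditions, which should preserve the Z geometry; the enal is used at once.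

Step 7
Reactants: 9 (S)-4-benzyl-2-oxazolidinone; 10 isovaleryl chloride
Product: 11 (S)-4-benzyl-3-(3-methylbutanoyl)oxazolidin-2-one
Conditions: Et3N, DMAP (cat.), CH2Cl2, 0 °C → rt
Reagents that add atoms: none
Why: DMAP-catalysed N-acylation of the oxazolidinone by the acid chloride; the auxiliary stereocentre is not involved.

Step 8
Reactants: 11 (S)-4-benzyl-3-(3-methylbutanoyl)oxazolidin-2-one; 8 (Z)-4-methyl-6-oxohex-4-en-1-yl N,N-diisopropylcarbamate
Product: 13 (S)-4-benzyl-3-[(2S,3R,4Z)-8-(N,N-diisopropylcarbamoyloxy)-3-hydroxy-5-methyl-2-(propan-2-yl)oct-4-enoyl]oxazolidin-2-one, via dibutylboron Z-enolate 12 (not isolated)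
Conditions: Bu2BOTf, Et3N, CH2Cl2, −78 → 0 °C; 8, −78 → −20 °C; pH 7 buffer, MeOH, H2O2, 0 °C
Reagents that add atoms: none
Why: Evans syn aldol; the Z-boron enolate 12 reacts through a Zimmerman–Traxler chair on the enolate face away from the benzyl group of the dipole-opposed auxiliary, which sets C7 (S) and C6 (R) in the 6,7-syn relationship. Adding the Z-enal to the preformed enolate at −78 °C limits Z to E isomerisation.

Step 9
Reactants: 13 (S)-4-benzyl-3-[(2S,3R,4Z)-8-(N,N-diisopropylcarbamoyloxy)-3-hydroxy-5-methyl-2-(propan-2-yl)oct-4-enoyl]oxazolidin-2-one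
Product: 14 (4Z,6R,7R)-6-hydroxy-7-(hydroxymethyl)-4,8-dimethylnon-4-en-1-yl N,N-diisopropylcarbamate
Conditions: LiBH4, MeOH (1 equiv), THF, 0 °C
Reagents that add atoms: none
Why: Reductive removal of the auxiliary by methanol-activated LiBH4 gives the C6,C8 diol and returns 9; the carbamate is not reduced and no stereocentre is touched (the C7 descriptor changes only because the priorities change).

Step 10
Reactants: 14 (4Z,6R,7R)-6-hydroxy-7-(hydroxymethyl)-4,8-dimethylnon-4-en-1-yl N,N-diisopropylcarbamate
Product: 15 (4Z,6R,7R)-4,8-dimethyl-6-(triethylsilyloxy)-7-[(triethylsilyloxy)methyl]non-4-en-1-yl N,N-diisopropylcarbamate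
Conditions: TESOTf, 2,6-lutidine, CH2Cl2, −78 → 0 °C
Reagents that add atoms: triethylsilyl trifluoromethanesulfonate (TESOTf), CC[Si](CC)(CC)OS(=O)(=O)C(F)(F)F
Why: Silylation of both hydroxyls in one operation; the primary C8 ether and the secondary C6 ether differ enough in reactivity to be told apart in step 12.

Step 11
Reactants: 15 (4Z,6R,7R)-4,8-dimethyl-6-(triethylsilyloxy)-7-[(triethylsilyloxy)methyl]non-4-en-1-yl N,N-diisopropylcarbamate; 16 isopropenylboronic acid pinacol ester
Product: 19 2-[(3R,6Z,8R,9R)-2,6,10-trimethyl-8-(triethylsilyloxy)-9-[(triethylsilyloxy)methyl]undeca-1,6-dien-3-yl]-4,4,5,5-tetramethyl-1,3,2-dioxaborolane, via lithiated carbamate 17 (not isolated), via lithium boronate complex 18 (not isolated)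
Conditions: s-BuLi, (−)-sparteine, Et2O, −78 °C; 16, −78 °C; MgBr2·OEt2, −78 → 35 °C
Reagents that add atoms: none
Why: Sparteine-mediated asymmetric α-lithiation of the primary carbamate removes the pro-S hydrogen at C1 to give 17, which captures 16 with retention to form 18; the isopropenyl group then shifts from boron to C1 with inversion and loss of the carbamate (lithiation–borylation, a stereospecific 1,2-metallate rearrangement), which sets C1 as R. The remote C6/C7 centres and the silyl ethers should not interfere at −78 °C.

Step 12
Reactants: 19 2-[(3R,6Z,8R,9R)-2,6,10-trimethyl-8-(triethylsilyloxy)-9-[(triethylsilyloxy)methyl]undeca-1,6-dien-3-yl]-4,4,5,5-tetramethyl-1,3,2-dioxaborolane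
Product: 21 (2S,3R,4Z,8R)-5,9-dimethyl-2-(propan-2-yl)-8-(4,4,5,5-tetramethyl-1,3,2-dioxaborolan-2-yl)-3-(triethylsilyloxy)deca-4,9-dienal, via alkoxydimethylsulfonium chloride 20 (not isolated)
Conditions: (COCl)2, DMSO, CH2Cl2, −78 → −40 °C; Et3N, −78 → −20 °C; cold work-up, used at once
Reagents that add atoms: none
Why: Swern oxidation applied directly to the bis-silyl ether; activated DMSO attacks the less hindered primary silyl ether oxygen, chloride removes the silyl group, and 20 collapses with base to the C8 aldehyde while the secondary allylic silyl ether persists. Low temperature limits C7 epimerisation and premature allylation, and the C–B bond should be inert to the reagent.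

Step 13
Reactants: 21 (2S,3R,4Z,8R)-5,9-dimethyl-2-(propan-2-yl)-8-(4,4,5,5-tetramethyl-1,3,2-dioxaborolan-2-yl)-3-(triethylsilyloxy)deca-4,9-dienal
Product: 23 (1(10)Z,4Z,6R,7R,8R)-4,10-dimethyl-7-(propan-2-yl)-6-(triethylsilyloxy)cyclodeca-1(10),4-dien-8-ol, via pinacol borate ester 22 (not isolated)
Conditions: PhMe, 1 mM (slow addition), 25 → 60 °C; then pH 7 buffer
Reagents that add atoms: none
Why: Proposed new method: the boron of the C1 pinacol boronate binds the C8 aldehyde oxygen and C9 attacks C8 through a six-membered Zimmerman–Traxler chair (B, O, C8, C9, C10, C1), a carbonyl allylation with allyl transposition of C9=C10 to C1=C10; the closest known reaction type is the intermolecular Z-selective, chirality-transferring allylboration of aldehydes by α-substituted 2-methylallyl pinacol boronates, together with intramolecular allylborations that close five- to seven-membered rings. The single ring is closed in a 10-exo-trig mode, with the C2–C7 tether spanning the 1,4-positions (C1 and C8) of the chair. Only chairs whose two tether ends are cis can be bridged, that is C2 axial with C7 equatorial or C2 equatorial with C7 axial, and both pass the 1R configuration to the same 8R carbinol, so the new C8 stereocentre is controlled by the C1 boronate stereocentre. Between these two, the C10 methyl group penalises an equatorial C2 through 1,2-allylic strain and an axial C7 would clash with a pinacol oxygen, so the axial-C2 chair should dominate; an axial C2 ends cis to C9, which is the Z C1=C10 olefin and also the less strained cis ring olefin. The step needs intramolecular to beat intermolecular allylation, which slow addition into 1 mM solution and the modest room-temperature reactivity of α-substituted pinacol boronates should secure, and it needs C6 and C7 untouched, which neutral thermal conditions secure. Mild hydrolysis of the B–O bond of 22 then releases 23 with the C6 silyl ether intact.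

Step 14
Reactants: 23 (1(10)Z,4Z,6R,7R,8R)-4,10-dimethyl-7-(propan-2-yl)-6-(triethylsilyloxy)cyclodeca-1(10),4-dien-8-ol; 24 4-(tert-butyldimethylsilyloxy)benzoic acid
Product: 26 (1(10)Z,4Z,6R,7R,8R)-4,10-dimethyl-7-(propan-2-yl)-6-(triethylsilyloxy)cyclodeca-1(10),4-dien-8-yl 4-(tert-butyldimethylsilyloxy)benzoate, via mixed anhydride 25 (not isolated)
Conditions: 24, 2,4,6-Cl3C6H2COCl, Et3N, THF, rt; then 23, DMAP, PhMe, rt → 40 °C
Reagents that add atoms: none
Why: Yamaguchi esterification; DMAP attacks mixed anhydride 25 at the unhindered 4-silyloxybenzoyl carbonyl (the other is shielded by two ortho chlorines) and the acylpyridinium acylates the C8 hydroxyl with retention, while the C6 silyl ether blocks the only other hydroxyl.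

Step 15
Reactants: 26 (1(10)Z,4Z,6R,7R,8R)-4,10-dimethyl-7-(propan-2-yl)-6-(triethylsilyloxy)cyclodeca-1(10),4-dien-8-yl 4-(tert-butyldimethylsilyloxy)benzoate
Product: 28 (1(10)Z,4Z,6R,7S,8R)-6-hydroxy-4,10-dimethyl-7-(propan-2-yl)cyclodeca-1(10),4-dien-8-yl 4-hydroxybenzoate, via C6-hydroxy aryl silyl ether 27 (not isolated)
Conditions: HF·pyridine, pyridine, THF, 0 °C → rt
Reagents that add atoms: none
Why: Fluoride-mediated cleavage of both Si–O bonds; the alkyl triethylsilyl ether should go first (27) and the aryl silyl ether second. The buffered, non-basic medium avoids 1,3-acyl migration from C8–O to C6–O and phenoxide formation, and limits ionisation of the allylic C6 alcohol.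

## Compound list

1 | neryl acetate, (2Z)-3,7-dimethylocta-2,6-dien-1-yl acetate | CC(C)=CCC/C(C)=C\COC(C)=O | starting material
2 | (Z)-5-(3,3-dimethyloxiran-2-yl)-3-methylpent-2-en-1-yl acetate (racemic at the epoxide carbon) | CC1(C)OC1CC/C(C)=C\COC(C)=O | intermediate
3 | (Z)-6,7-dihydroxy-3,7-dimethyloct-2-en-1-yl acetate (racemic glycol, not isolated) | CC(C)(O)C(O)CC/C(C)=C\COC(C)=O | intermediate
4 | (Z)-3-methyl-6-oxohex-2-en-1-yl acetate | O=CCC/C(C)=C\COC(C)=O | intermediate
5 | (Z)-6-hydroxy-3-methylhex-2-en-1-yl acetate | OCCC/C(C)=C\COC(C)=O | intermediate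
6 | (Z)-6-(N,N-diisopropylcarbamoyloxy)-3-methylhex-2-en-1-yl acetate | CC(C)N(C(C)C)C(=O)OCCC/C(C)=C\COC(C)=O | intermediate
7 | (Z)-6-hydroxy-4-methylhex-4-en-1-yl N,N-diisopropylcarbamate | CC(C)N(C(C)C)C(=O)OCCC/C(C)=C\CO | intermediate
8 | (Z)-4-methyl-6-oxohex-4-en-1-yl N,N-diisopropylcarbamate | CC(C)N(C(C)C)C(=O)OCCC/C(C)=C\C=O | intermediate
9 | (S)-4-benzyl-2-oxazolidinone | O=C1N[C@@H](Cc2ccccc2)CO1 | starting material
10 | isovaleryl chloride (3-methylbutanoyl chloride) | CC(C)CC(Cl)=O | starting material
11 | (S)-4-benzyl-3-(3-methylbutanoyl)oxazolidin-2-one | CC(C)CC(=O)N1[C@@H](Cc2ccccc2)COC1=O | intermediate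
12 | dibutylboron (Z)-enolate of 11 (not isolated) | CCCCB(CCCC)O/C(=C\C(C)C)N1[C@@H](Cc2ccccc2)COC1=O | intermediate
13 | (S)-4-benzyl-3-[(2S,3R,4Z)-8-(N,N-diisopropylcarbamoyloxy)-3-hydroxy-5-methyl-2-(propan-2-yl)oct-4-enoyl]oxazolidin-2-one | CC(C)N(C(C)C)C(=O)OCCC/C(C)=C\[C@@H](O)[C@H](C(C)C)C(=O)N1[C@@H](Cc2ccccc2)COC1=O | intermediate
14 | (4Z,6R,7R)-6-hydroxy-7-(hydroxymethyl)-4,8-dimethylnon-4-en-1-yl N,N-diisopropylcarbamate | CC(C)N(C(C)C)C(=O)OCCC/C(C)=C\[C@@H](O)[C@H](C(C)C)CO | intermediate
15 | (4Z,6R,7R)-4,8-dimethyl-6-(triethylsilyloxy)-7-[(triethylsilyloxy)methyl]non-4-en-1-yl N,N-diisopropylcarbamate | CC(C)N(C(C)C)C(=O)OCCC/C(C)=C\[C@@H](O[Si](CC)(CC)CC)[C@H](C(C)C)CO[Si](CC)(CC)CC | intermediate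
16 | isopropenylboronic acid pinacol ester | C=C(C)B1OC(C)(C)C(C)(C)O1 | starting material
17 | (S)-C1-lithiated carbamate of 15 (sparteine ligand omitted, not isolated) | [Li][C@H](OC(=O)N(C(C)C)C(C)C)CC/C(C)=C\[C@@H](O[Si](CC)(CC)CC)[C@H](C(C)C)CO[Si](CC)(CC)CC | intermediate
18 | lithium boronate complex of 17 with 16 (C1 S, not isolated) | [Li+].C=C(C)[B-]1(OC(C)(C)C(C)(C)O1)[C@H](OC(=O)N(C(C)C)C(C)C)CC/C(C)=C\[C@@H](O[Si](CC)(CC)CC)[C@H](C(C)C)CO[Si](CC)(CC)CC | intermediate
19 | 2-[(3R,6Z,8R,9R)-2,6,10-trimethyl-8-(triethylsilyloxy)-9-[(triethylsilyloxy)methyl]undeca-1,6-dien-3-yl]-4,4,5,5-tetramethyl-1,3,2-dioxaborolane | C=C(C)[C@H](B1OC(C)(C)C(C)(C)O1)CC/C(C)=C\[C@@H](O[Si](CC)(CC)CC)[C@H](C(C)C)CO[Si](CC)(CC)CC | intermediate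
20 | C8 alkoxydimethylsulfonium chloride derived from 19 (not isolated) | C=C(C)[C@H](B1OC(C)(C)C(C)(C)O1)CC/C(C)=C\[C@@H](O[Si](CC)(CC)CC)[C@H](C(C)C)CO[S+](C)C.[Cl-] | intermediate
21 | (2S,3R,4Z,8R)-5,9-dimethyl-2-(propan-2-yl)-8-(4,4,5,5-tetramethyl-1,3,2-dioxaborolan-2-yl)-3-(triethylsilyloxy)deca-4,9-dienal | C=C(C)[C@H](B1OC(C)(C)C(C)(C)O1)CC/C(C)=C\[C@@H](O[Si](CC)(CC)CC)[C@H](C(C)C)C=O | intermediate
22 | C8 pinacol borate ester of 23 (not isolated) | C/C1=C/[C@@H](O[Si](CC)(CC)CC)[C@H](C(C)C)[C@H](OB2OC(C)(C)C(C)(C)O2)C/C(C)=C\CC1 | intermediate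
23 | (1(10)Z,4Z,6R,7R,8R)-4,10-dimethyl-7-(propan-2-yl)-6-(triethylsilyloxy)cyclodeca-1(10),4-dien-8-ol (target numbering) | C/C1=C/[C@@H](O[Si](CC)(CC)CC)[C@H](C(C)C)[C@H](O)C/C(C)=C\CC1 | intermediate
24 | 4-(tert-butyldimethylsilyloxy)benzoic acid | CC(C)(C)[Si](C)(C)Oc1ccc(cc1)C(O)=O | starting material
25 | 4-(tert-butyldimethylsilyloxy)benzoic 2,4,6-trichlorobenzoic anhydride (not isolated) | CC(C)(C)[Si](C)(C)Oc1ccc(cc1)C(=O)OC(=O)c1c(Cl)cc(Cl)cc1Cl | intermediate
26 | (1(10)Z,4Z,6R,7R,8R)-4,10-dimethyl-7-(propan-2-yl)-6-(triethylsilyloxy)cyclodeca-1(10),4-dien-8-yl 4-(tert-butyldimethylsilyloxy)benzoate | C/C1=C/[C@@H](O[Si](CC)(CC)CC)[C@H](C(C)C)[C@H](OC(=O)c2ccc(O[Si](C)(C)C(C)(C)C)cc2)C/C(C)=C\CC1 | intermediate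
27 | (1(10)Z,4Z,6R,7S,8R)-6-hydroxy-4,10-dimethyl-7-(propan-2-yl)cyclodeca-1(10),4-dien-8-yl 4-(tert-butyldimethylsilyloxy)benzoate (not isolated) | C/C1=C/[C@@H](O)[C@H](C(C)C)[C@H](OC(=O)c2ccc(O[Si](C)(C)C(C)(C)C)cc2)C/C(C)=C\CC1 | intermediate
28 | (1(10)Z,4Z,6R,7S,8R)-6-hydroxy-4,10-dimethyl-7-(propan-2-yl)cyclodeca-1(10),4-dien-8-yl 4-hydroxybenzoate | C/C1=C/[C@@H](O)[C@H](C(C)C)[C@H](OC(=O)c2ccc(O)cc2)C/C(C)=C\CC1 | target

## Step count and least certain steps

Total step count: 15. Longest linear sequence: 14 (steps 1–6 and 8–15, from 1); step 7 is a one-step branch.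

Step 13 (bears the label "Proposed new method:"). Most likely to go wrong: intermolecular allylboration and oligomerisation outrunning the slow closure of a strained ten-membered ring, or reaction through a boat-like or the alternative chair geometry with loss of C8 or olefin control. A slow closure also leaves time for C7 epimerisation or β-elimination of the aldehyde. Fallback, known chemistry only, sets out from 11 and returns at 23:
- 11 would undergo the boron aldol of step 8 with acrolein to give (S)-4-benzyl-3-[(2S,3R)-3-hydroxy-2-isopropylpent-4-enoyl]oxazolidin-2-one F1.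
- F1 would be silylated (TESOTf, 2,6-lutidine) to (S)-4-benzyl-3-[(2S,3R)-2-isopropyl-3-(triethylsilyloxy)pent-4-enoyl]oxazolidin-2-one F2, reduced (LiBH4, MeOH, THF) to (2R,3R)-2-isopropyl-3-(triethylsilyloxy)pent-4-en-1-ol F3, and oxidised (Dess–Martin periodinane, NaHCO3) to (2S,3R)-2-isopropyl-3-(triethylsilyloxy)pent-4-enal F4.
- Purchasable 4-methylpent-4-en-1-ol would be carbamoylated to 4-methylpent-4-en-1-yl N,N-diisopropylcarbamate F5 and taken through the lithiation–borylation of step 11 with 16, here on a substrate without other functionality, to (R)-2-(2,6-dimethylhepta-1,6-dien-3-yl)-4,4,5,5-tetramethyl-1,3,2-dioxaborolane F6.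
- Intermolecular allylboration of F4 by F6 (CH2Cl2, rt) is the established Z-selective, chirality-transferring reaction and should give (3R,4R,5R,7Z)-7,11-dimethyl-4-(propan-2-yl)-3-(triethylsilyloxy)dodeca-1,7,11-trien-5-ol F7.
- Ring-closing metathesis of F7 between the C5 vinyl group and the C4 1,1-disubstituted olefin (second-generation Grubbs catalyst, RuCl2(=CHPh)(H2IMes)(PCy3), dilute PhMe, 40–80 °C) would close C4=C5 and return to 23. The cis geometry is favoured because a trans olefin beside the existing cis olefin in a ten-membered 1,5-diene is far more strained.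

Step 11. Most likely to go wrong: incomplete 1,2-shift of the hindered boronate complex (reversion to carbenoid and boronic ester on warming), or metallation away from C1, giving low conversion and erosion of the C1 configuration. Fallback sets out from 15 and returns at 19:
- Reductive removal of the carbamoyl group (LiAlH4, THF, 0 °C → reflux) would give (4Z,6R,7R)-4,8-dimethyl-6-(triethylsilyloxy)-7-[(triethylsilyloxy)methyl]non-4-en-1-ol F8.
- Acylation with 2,4,6-triisopropylbenzoyl chloride (Et3N, DMAP, CH2Cl2, 40 °C) would give the hindered benzoate (4Z,6R,7R)-4,8-dimethyl-6-(triethylsilyloxy)-7-[(triethylsilyloxy)methyl]non-4-en-1-yl 2,4,6-triisopropylbenzoate F9.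
- Lithiation of F9 with s-BuLi and (−)-sparteine and borylation with 16 uses a different carbenoid precursor class whose boronate complex carries a better leaving group and should rearrange below room temperature without Lewis acid, giving 19.

Step 12. Most likely to go wrong: loss of the secondary silyl ether to the HCl generated, electrophilic attack of activated DMSO on the allylboronate, or C7 epimerisation during the base stage. Fallback sets out from 19 and returns at 21:
- Selective solvolysis of the primary silyl ether (PPTS, MeOH/CH2Cl2, −10 °C) would give (2R,3R,4Z,8R)-5,9-dimethyl-2-(propan-2-yl)-8-(4,4,5,5-tetramethyl-1,3,2-dioxaborolan-2-yl)-3-(triethylsilyloxy)deca-4,9-dien-1-ol F10.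
- Oxidation of F10 under non-acidic, non-electrophilic conditions (Dess–Martin periodinane, NaHCO3, CH2Cl2, 0 °C) separates desilylation from oxidation and gives 21.

Step 14. Most likely to go wrong: slow acylation of the hindered ring alcohol, which allows disproportionation of the mixed anhydride and transfer of the wrong acyl group. Fallback sets out from 23 and 24 and returns at 26:
- 24 would be converted under neutral conditions (1-chloro-N,N,2-trimethylprop-1-en-1-amine, CH2Cl2) into 4-(tert-butyldimethylsilyloxy)benzoyl chloride F11.
- The lithium alkoxide of 23 (LiN(SiMe3)2, THF, −78 °C) would be acylated by F11, replacing nucleophilic catalysis on the neutral alcohol by alkoxide acylation, to give 26.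

## Further compounds

F1 | step 13 | (S)-4-benzyl-3-[(2S,3R)-3-hydroxy-2-isopropylpent-4-enoyl]oxazolidin-2-one | C=C[C@@H](O)[C@H](C(C)C)C(=O)N1[C@@H](Cc2ccccc2)COC1=O
F2 | step 13 | (S)-4-benzyl-3-[(2S,3R)-2-isopropyl-3-(triethylsilyloxy)pent-4-enoyl]oxazolidin-2-one | C=C[C@@H](O[Si](CC)(CC)CC)[C@H](C(C)C)C(=O)N1[C@@H](Cc2ccccc2)COC1=O
F3 | step 13 | (2R,3R)-2-isopropyl-3-(triethylsilyloxy)pent-4-en-1-ol | C=C[C@@H](O[Si](CC)(CC)CC)[C@H](C(C)C)CO
F4 | step 13 | (2S,3R)-2-isopropyl-3-(triethylsilyloxy)pent-4-enal | C=C[C@@H](O[Si](CC)(CC)CC)[C@H](C(C)C)C=O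
F5 | step 13 | 4-methylpent-4-en-1-yl N,N-diisopropylcarbamate | C=C(C)CCCOC(=O)N(C(C)C)C(C)C
F6 | step 13 | (R)-2-(2,6-dimethylhepta-1,6-dien-3-yl)-4,4,5,5-tetramethyl-1,3,2-dioxaborolane | C=C(C)[C@H](B1OC(C)(C)C(C)(C)O1)CCC(C)=C
F7 | step 13 | (3R,4R,5R,7Z)-7,11-dimethyl-4-(propan-2-yl)-3-(triethylsilyloxy)dodeca-1,7,11-trien-5-ol | C=C[C@@H](O[Si](CC)(CC)CC)[C@H](C(C)C)[C@H](O)C/C(C)=C\CCC(C)=C
F8 | step 11 | (4Z,6R,7R)-4,8-dimethyl-6-(triethylsilyloxy)-7-[(triethylsilyloxy)methyl]non-4-en-1-ol | OCCC/C(C)=C\[C@@H](O[Si](CC)(CC)CC)[C@H](C(C)C)CO[Si](CC)(CC)CC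
F9 | step 11 | (4Z,6R,7R)-4,8-dimethyl-6-(triethylsilyloxy)-7-[(triethylsilyloxy)methyl]non-4-en-1-yl 2,4,6-triisopropylbenzoate | CC(C)c1cc(C(C)C)c(C(=O)OCCC/C(C)=C\[C@@H](O[Si](CC)(CC)CC)[C@H](C(C)C)CO[Si](CC)(CC)CC)c(C(C)C)c1
F10 | step 12 | (2R,3R,4Z,8R)-5,9-dimethyl-2-(propan-2-yl)-8-(4,4,5,5-tetramethyl-1,3,2-dioxaborolan-2-yl)-3-(triethylsilyloxy)deca-4,9-dien-1-ol | C=C(C)[C@H](B1OC(C)(C)C(C)(C)O1)CC/C(C)=C\[C@@H](O[Si](CC)(CC)CC)[C@H](C(C)C)CO
F11 | step 14 | 4-(tert-butyldimethylsilyloxy)benzoyl chloride | CC(C)(C)[Si](C)(C)Oc1ccc(cc1)C(Cl)=O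
A1 | alternative 1 | 6-hydroxy-7-isopropenyl-8-(4-methoxybenzyloxy) (Z,Z)-cyclodeca-1(10),4-diene, product of the ring contraction | C/C1=C/[C@@H](O)[C@H](C(C)=C)[C@H](OCc2ccc(OC)cc2)C/C(C)=C\CC1
A2 | alternative 1 | thirteen-membered bis-allylic ether (C6–O–CH2–C(CH3)=C7, E at that olefin, C8 R) | C/C1=C/COC/C(C)=C/[C@H](OCc2ccc(OC)cc2)C/C(C)=C\CC1
A3 | alternative 2 | 2-phenylsulfonyl (Z,Z)-cyclodeca-1(10),4-diene with C6 OTBS, C7 isopropyl, C8 OPMB (C2 epimers) | C/C1=C/[C@@H](O[Si](C)(C)C(C)(C)C)[C@H](C(C)C)[C@H](OCc2ccc(OC)cc2)C/C(C)=C\C(S(=O)(=O)c2ccccc2)C1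
A4 | alternative 2 | open-chain C2 allylic phenyl sulfone with C3 allylic chloride | ClC/C(C)=C\[C@@H](O[Si](C)(C)C(C)(C)C)[C@H](C(C)C)[C@H](OCc1ccc(OC)cc1)C/C(C)=C\CS(=O)(=O)c1ccccc1
A5 | alternative 2 | desulfonylated ring compound with C6 OTBS and C8 OPMB | C/C1=C/[C@@H](O[Si](C)(C)C(C)(C)C)[C@H](C(C)C)[C@H](OCc2ccc(OC)cc2)C/C(C)=C\CC1
A6 | alternative 3 | bis-silylated target (C6 OTBS, aryl OTIPS) | C/C1=C/[C@@H](O[Si](C)(C)C(C)(C)C)[C@H](C(C)C)[C@H](OC(=O)c2ccc(O[Si](C(C)C)(C(C)C)C(C)C)cc2)C/C(C)=C\CC1
A7 | alternative 3 | open-chain (Z)-C4 alkenyl iodide with terminal C2=C3 vinyl group | I/C(C)=C\[C@@H](O[Si](C)(C)C(C)(C)C)[C@H](C(C)C)[C@H](OC(=O)c1ccc(O[Si](C(C)C)(C(C)C)C(C)C)cc1)C/C(C)=C\C=C
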